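**Retrosynthetic overview**
- Feature: in ring A of unit 2 (the 7-methoxyflavone half), C8 carries C3' of ring B of unit 1. C8 lies between C7–OMe and C8a–O1, and C5 holds a third, different oxygen, so a coupling at C8 would be doubly ortho-hindered and the three oxygens would still need differentiating.
- Key disconnection: ring A of unit 2 is built around the aryl group already in place, by Danheiser benzannulation of an aryl methyl ynol ether with the vinylketene from 3-ethoxycyclobutenone (bonds C8–C8a, C6–C7, C4a–C8a).
- Ring C of unit 2: O1–C2 by oxa-Michael addition of the free C8a hydroxyl to an arylpropiolate, then C4–C4a by tethered Friedel–Crafts acylation.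
- Ring C of unit 1: the benzoate carbon on ring B becomes C2 through Baker–Venkataraman rearrangement and cyclodehydration with a phloroacetophenone diether; BCl3 dealkylation comes last.
- Order of ring formation: ring A of unit 2, ring C of unit 2, ring C of unit 1. Both rings B and ring A of unit 1 are bought.

Key step: step 4

Assumption: the target SMILES carries no stereodescriptor, so the C3'–C8 biaryl axis is not controlled; unit 1 is the 5,7,4'-trihydroxyflavone half (joined at C3'), unit 2 is the 7-methoxyflavone half (joined at C8), and flavone numbering is used for ring A of unit 2 from step 4 on.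

**Step 1**
Reactants: 1 methyl 4-hydroxybenzoate
Product: 2 methyl 4-hydroxy-3-iodobenzoate
Conditions: ICl (1.05 equiv), AcOH, 65 °C
Reagents that add atoms: iodine monochloride, ClI
Why: Electrophilic aromatic iodination, in which the hydroxyl directs ortho (its para position is taken by the ester), both ortho sites are equivalent, and one equivalent of ICl on the ester-deactivated ring should stop at the monoiodide.

**Step 2**
Reactants: 2 methyl 4-hydroxy-3-iodobenzoate
Product: 3 methyl 3-iodo-4-isopropoxybenzoate
Conditions: 2-bromopropane, K2CO3, DMF, 60 °C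
Reagents that add atoms: 2-bromopropane, CC(C)Br
Why: Williamson etherification of the acidic iodophenol; the isopropyl ether survives base, heat, organometallics and trifluoroacetic anhydride and can later be cleaved by BCl3 beside an aryl methyl ether.

**Step 3**
Reactants: 3 methyl 3-iodo-4-isopropoxybenzoate; 4 chloroacetaldehyde dimethyl acetal
Product: 7 methyl 4-isopropoxy-3-(methoxyethynyl)benzoate, via lithium methoxyacetylide 5 (not isolated), via (methoxyethynyl)zinc chloride 6 (not isolated)
Conditions: 4 (1.5 equiv), LiNEt2 (4.6 equiv), THF, −78 → 0 °C; ZnCl2 (3.2 equiv), 0 °C; then 3, Pd(PPh3)4 (5 mol %), rt → 45 °C; filtration through basic alumina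
Reagents that add atoms: none
Why: The amide base acts three times on the chloroacetal (loss of methanol, loss of HCl, deprotonation) to give the acetylide, which after transmetalation to zinc undergoes Negishi alkynylation of the aryl iodide at zerovalent palladium, a coupling known for alkoxyethynylzinc halides and mild enough for the methyl ester.

**Step 4**
Reactants: 7 methyl 4-isopropoxy-3-(methoxyethynyl)benzoate; 8 3-ethoxycyclobut-2-en-1-one
Product: 13 methyl 3-(4-ethoxy-2-hydroxy-6-methoxyphenyl)-4-isopropoxybenzoate, via vinylketene 9 (not isolated), via 4-vinylcyclobutenone 10 (not isolated), via dienylketene 11 (not isolated), via cyclohexadienone 12 (not isolated)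
Conditions: 8 (2 equiv, in two portions), toluene (0.5 M), sealed tube, argon, 80 → 120 °C; then K2CO3 (cat.), MeOH, rt
Reagents that add atoms: none
Why: Danheiser benzannulation: heat opens 8 by 4π electrocyclic ring opening to vinylketene 9, and ynol ether 7 adds [2+2] across the ketene C=C, its aryl-bearing carbon bonding to the ketene carbonyl carbon (C8–C8a) and its methoxy-bearing carbon to the ketene α-carbon (C6–C7), to give 4-vinylcyclobutenone 10. A second, reversible 4π opening gives dienylketene 11, ring A of unit 2 closes by 6π electrocyclization (C4a–C8a) to cyclohexadienone 12, and tautomerization delivers phenol 13. The closest known reaction type is the benzannulation of alkyl-substituted cyclobutenones with alkoxy- and siloxyalkynes to resorcinol monoethers; a 3-alkoxycyclobutenone combined with an ortho-alkoxyaryl ynol ether is a new pairing within that class and carries the risk of the route. The selectivity needed is the regiochemistry of the [2+2] step, and it is secured by the oxygen lone pair of the ynol ether, which makes the aryl-bearing carbon the nucleophilic one, so that the aryl group ends between the free hydroxyl (future O1) and the methoxy group (7-OMe) and the ethoxy group ends at C5. No stereocentre has to be set: the sp3 carbon of 10 forms racemic and is lost on ring opening, and only the geometric isomer of 11 with the ketene and ethoxyvinyl groups cis can cyclize, the reversible opening feeding it. The methyl ynol ether has no β-hydrogen, so the retro-ene loss of alkene that consumes ethyl and tert-butyl ynol ethers on heating is closed, and the final methanolysis returns any 13 that excess 9 has acylated at oxygen.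

**Step 5**
Reactants: 14 4-iodophenol
Product: 15 1-iodo-4-isopropoxybenzene
Conditions: 2-bromopropane, K2CO3, DMF, 60 °C
Reagents that add atoms: 2-bromopropane, CC(C)Br
Why: Williamson etherification that puts the same BCl3-labile protecting group on the future 4'-oxygen of unit 2.

**Step 6**
Reactants: 15 1-iodo-4-isopropoxybenzene; 16 ethyl propiolate
Product: 17 ethyl 3-(4-isopropoxyphenyl)propiolate
Conditions: 16 (3 equiv), PdCl2(PPh3)2 (2 mol %), CuI (4 mol %), K2CO3, THF, 65 °C
Reagents that add atoms: none
Why: Sonogashira coupling run with an inorganic base, because amine bases add to the propiolate, and with an aryl iodide that is reactive enough despite its donor substituent.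

**Step 7**
Reactants: 13 methyl 3-(4-ethoxy-2-hydroxy-6-methoxyphenyl)-4-isopropoxybenzoate; 17 ethyl 3-(4-isopropoxyphenyl)propiolate
Product: 18 methyl 3-(4-ethoxy-2-{[(Z)-3-ethoxy-1-(4-isopropoxyphenyl)-3-oxoprop-1-en-1-yl]oxy}-6-methoxyphenyl)-4-isopropoxybenzoate
Conditions: 17 (1.5 equiv), Cs2CO3 (0.5 equiv), dry DMF, 90 °C
Reagents that add atoms: none
Why: Base-catalysed oxa-Michael addition of the phenoxide to the aryl-bearing β-carbon of the ynoate forms O1–C2 (first stage of the classical aryloxycinnamate route to flavones); anti addition should favour the Z isomer drawn, and any E isomer is carried along because both converge in step 9.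

**Step 8**
Reactants: 18 oxa-Michael adduct (diester)
Product: 19 3-(2-{[(Z)-2-carboxy-1-(4-isopropoxyphenyl)ethenyl]oxy}-4-ethoxy-6-methoxyphenyl)-4-isopropoxybenzoic acid
Conditions: LiOH (6 equiv), THF/MeOH/H2O, 45 °C; cold 1 M HCl to pH 3
Reagents that add atoms: lithium hydroxide, [Li+].[OH-]
Why: Saponification of both esters in one operation frees the cinnamic acid for ring closure and the benzoic acid needed in step 11, and the cold, mild acidification guards the β-aryloxycinnamic acid against protodecarboxylation.

**Step 9**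
Reactants: 19 diacid
Product: 22 3-[5-ethoxy-7-methoxy-2-(4-isopropoxyphenyl)-4-oxo-4H-chromen-8-yl]-4-isopropoxybenzoic acid, via bis(mixed anhydride) 20 (not isolated), via flavone mixed anhydride 21 (not isolated)
Conditions: (CF3CO)2O (4 equiv), CH2Cl2, 0 °C → rt; then H2O
Reagents that add atoms: none
Why: Intramolecular Friedel–Crafts acylation through the mixed trifluoroacetic anhydride closes the six-membered ring C of unit 2 (C4–C4a) at the only free position ortho to O1, which is also para to 7-OMe and ortho to 5-OEt, while the liberated acid equilibrates the alkene geometry and the aroyl trifluoroacetate, having no arene within reach, returns to the acid on hydrolysis.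

**Step 10**
Reactants: 23 2,4,6-trihydroxyacetophenone
Product: 24 2-hydroxy-4,6-diisopropoxyacetophenone
Conditions: 2-bromopropane (2.3 equiv), K2CO3, DMF, 60 °C
Reagents that add atoms: 2-bromopropane, CC(C)Br
Why: Chemoselective Williamson etherification, in which one hydroxyl stays hydrogen-bonded to the acetyl group, is the least nucleophilic, and remains free when the halide is limited to about two equivalents.

**Step 11**
Reactants: 22 flavone acid; 24 2-hydroxy-4,6-diisopropoxyacetophenone
Product: 25 2-acetyl-3,5-diisopropoxyphenyl 3-[5-ethoxy-7-methoxy-2-(4-isopropoxyphenyl)-4-oxo-4H-chromen-8-yl]-4-isopropoxybenzoate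
Conditions: EDC·HCl (1.5 equiv), DMAP (0.2 equiv), CH2Cl2, rt
Reagents that add atoms: none
Why: Steglich-type carbodiimide esterification with DMAP as acyl-transfer catalyst, a standard way to acylate hydrogen-bonded 2-hydroxyacetophenones under near-neutral conditions that leave the flavone untouched.

**Step 12**
Reactants: 25 aryl ester
Product: 26 1-(2-hydroxy-4,6-diisopropoxyphenyl)-3-{3-[5-ethoxy-7-methoxy-2-(4-isopropoxyphenyl)-4-oxo-4H-chromen-8-yl]-4-isopropoxyphenyl}propane-1,3-dione
Conditions: LiHMDS (3 equiv), THF, −78 → 0 °C; 1 M HCl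
Reagents that add atoms: none
Why: Baker–Venkataraman rearrangement, in which the methyl ketone enolate attacks the neighbouring aryl ester through a six-membered transition state and the acyl group moves from O to C, with a non-nucleophilic amide base that avoids attack at C2 of the finished pyranone of unit 2.

**Step 13**
Reactants: 26 1,3-diketone
Product: 27 8-[5-(5,7-diisopropoxy-4-oxo-4H-chromen-2-yl)-2-isopropoxyphenyl]-5-ethoxy-7-methoxy-2-(4-isopropoxyphenyl)-4H-chromen-4-one
Conditions: p-TsOH·H2O (20 mol %), toluene, 100 °C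
Reagents that add atoms: none
Why: Acid-catalysed cyclodehydration of the 2-hydroxyaryl 1,3-diketone (hemiketal formation at the aroyl carbonyl, then loss of water) closes ring C of unit 1 under catalytic sulfonic acid that aryl isopropyl ethers tolerate.

**Step 14**
Reactants: 27 fully protected biflavone
Product: 28 target
Conditions: BCl3 (15 equiv, 1 M in CH2Cl2), CH2Cl2, −78 °C → rt; then H2O
Reagents that add atoms: none
Why: Lewis acid ether cleavage graded by mechanism, in which BCl3 readily ionizes the secondary isopropyl ethers and cleaves the 5-ethoxy group of unit 2 under chelation to the peri carbonyl, whereas the unchelated primary 7-methyl ether is of a type known to resist BCl3 at or below room temperature.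

**Compound list**
1 | methyl 4-hydroxybenzoate | COC(=O)c1ccc(O)cc1 | starting material
2 | methyl 4-hydroxy-3-iodobenzoate | COC(=O)c1ccc(O)c(I)c1 | intermediate
3 | methyl 3-iodo-4-isopropoxybenzoate | COC(=O)c1ccc(OC(C)C)c(I)c1 | intermediate
4 | chloroacetaldehyde dimethyl acetal (2-chloro-1,1-dimethoxyethane) | COC(CCl)OC | starting material
5 | lithium methoxyacetylide | [Li]C#COC | intermediate
6 | (methoxyethynyl)zinc chloride | Cl[Zn]C#COC | intermediate
7 | methyl 4-isopropoxy-3-(methoxyethynyl)benzoate | COC#Cc1cc(C(=O)OC)ccc1OC(C)C | intermediate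
8 | 3-ethoxycyclobut-2-en-1-one | CCOC1=CC(=O)C1 | starting material
9 | 3-ethoxybuta-1,3-dien-1-one (vinylketene) | C=C(OCC)C=C=O | intermediate
10 | methyl 3-[3-(1-ethoxyethenyl)-2-methoxy-4-oxocyclobut-1-en-1-yl]-4-isopropoxybenzoate (racemic) | COC1=C(c2cc(C(=O)OC)ccc2OC(C)C)C(=O)C1C(=C)OCC | intermediate
11 | methyl 3-[(3E)-5-ethoxy-3-methoxy-1-oxohexa-1,3,5-trien-2-yl]-4-isopropoxybenzoate (dienylketene) | O=C=C(c1cc(C(=O)OC)ccc1OC(C)C)/C(OC)=C\C(=C)OCC | intermediate
12 | methyl 3-(4-ethoxy-2-methoxy-6-oxocyclohexa-1,3-dien-1-yl)-4-isopropoxybenzoate | CCOC1=CC(OC)=C(c2cc(C(=O)OC)ccc2OC(C)C)C(=O)C1 | intermediate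
13 | methyl 3-(4-ethoxy-2-hydroxy-6-methoxyphenyl)-4-isopropoxybenzoate | COc1cc(OCC)cc(O)c1-c1cc(C(=O)OC)ccc1OC(C)C | intermediate
14 | 4-iodophenol | Oc1ccc(I)cc1 | starting material
15 | 1-iodo-4-isopropoxybenzene | CC(C)Oc1ccc(I)cc1 | intermediate
16 | ethyl propiolate | C#CC(=O)OCC | starting material
17 | ethyl 3-(4-isopropoxyphenyl)propiolate | CCOC(=O)C#Cc1ccc(OC(C)C)cc1 | intermediate
18 | methyl 3-(4-ethoxy-2-{[(Z)-3-ethoxy-1-(4-isopropoxyphenyl)-3-oxoprop-1-en-1-yl]oxy}-6-methoxyphenyl)-4-isopropoxybenzoate | CCOC(=O)/C=C(\Oc1cc(OCC)cc(OC)c1-c1cc(C(=O)OC)ccc1OC(C)C)c1ccc(OC(C)C)cc1 | intermediate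
19 | 3-(2-{[(Z)-2-carboxy-1-(4-isopropoxyphenyl)ethenyl]oxy}-4-ethoxy-6-methoxyphenyl)-4-isopropoxybenzoic acid | OC(=O)/C=C(\Oc1cc(OCC)cc(OC)c1-c1cc(C(=O)O)ccc1OC(C)C)c1ccc(OC(C)C)cc1 | intermediate
20 | bis(trifluoroacetic) mixed anhydride of 19 | FC(F)(F)C(=O)OC(=O)/C=C(\Oc1cc(OCC)cc(OC)c1-c1cc(C(=O)OC(=O)C(F)(F)F)ccc1OC(C)C)c1ccc(OC(C)C)cc1 | intermediate
21 | trifluoroacetic mixed anhydride of 22 | CCOc1cc(OC)c(-c2cc(C(=O)OC(=O)C(F)(F)F)ccc2OC(C)C)c2oc(-c3ccc(OC(C)C)cc3)cc(=O)c12 | intermediate
22 | 3-[5-ethoxy-7-methoxy-2-(4-isopropoxyphenyl)-4-oxo-4H-chromen-8-yl]-4-isopropoxybenzoic acid | CCOc1cc(OC)c(-c2cc(C(=O)O)ccc2OC(C)C)c2oc(-c3ccc(OC(C)C)cc3)cc(=O)c12 | intermediate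
23 | 2,4,6-trihydroxyacetophenone | CC(=O)c1c(O)cc(O)cc1O | starting material
24 | 2-hydroxy-4,6-diisopropoxyacetophenone | CC(=O)c1c(O)cc(OC(C)C)cc1OC(C)C | intermediate
25 | 2-acetyl-3,5-diisopropoxyphenyl 3-[5-ethoxy-7-methoxy-2-(4-isopropoxyphenyl)-4-oxo-4H-chromen-8-yl]-4-isopropoxybenzoate | CCOc1cc(OC)c(-c2cc(C(=O)Oc3cc(OC(C)C)cc(OC(C)C)c3C(C)=O)ccc2OC(C)C)c2oc(-c3ccc(OC(C)C)cc3)cc(=O)c12 | intermediate
26 | 1-(2-hydroxy-4,6-diisopropoxyphenyl)-3-{3-[5-ethoxy-7-methoxy-2-(4-isopropoxyphenyl)-4-oxo-4H-chromen-8-yl]-4-isopropoxyphenyl}propane-1,3-dione | CCOc1cc(OC)c(-c2cc(C(=O)CC(=O)c3c(O)cc(OC(C)C)cc3OC(C)C)ccc2OC(C)C)c2oc(-c3ccc(OC(C)C)cc3)cc(=O)c12 | intermediate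
27 | 8-[5-(5,7-diisopropoxy-4-oxo-4H-chromen-2-yl)-2-isopropoxyphenyl]-5-ethoxy-7-methoxy-2-(4-isopropoxyphenyl)-4H-chromen-4-one | CCOc1cc(OC)c(-c2cc(-c3cc(=O)c4c(OC(C)C)cc(OC(C)C)cc4o3)ccc2OC(C)C)c2oc(-c3ccc(OC(C)C)cc3)cc(=O)c12 | intermediate
28 | target | COc1cc(O)c2c(=O)cc(-c3ccc(O)cc3)oc2c1-c1cc(-c2cc(=O)c3c(O)cc(O)cc3o2)ccc1O | target

**Total step count:** 14. **Longest linear sequence:** 11 (steps 1, 2, 3, 4, 7, 8, 9, 11, 12, 13, 14).

**Steps most likely to fail**

**Step 4.**
- What may go wrong: ring opening of the donor-stabilized cyclobutenone may need temperatures at which the ynol ether decays. Self-reaction of the vinylketene may also outrun its capture by the hindered alkyne.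
- Approach of the fallback: it sets out from 3 and comes back at 13. It replaces arene construction with a cross-coupling followed by desymmetrization.
- Boronic acid partner: phloroglucinol is mono-ethylated (EtOH, H2SO4, reflux) to 5-ethoxybenzene-1,3-diol F1. This is protected (MOMCl, i-Pr2NEt, CH2Cl2) as 1-ethoxy-3,5-bis(methoxymethoxy)benzene F2. Lithiation between the two acetal oxygens (n-BuLi, THF, 0 °C) gives [4-ethoxy-2,6-bis(methoxymethoxy)phenyl]lithium F3, and borylation (B(OMe)3, then aq. NH4Cl) gives [4-ethoxy-2,6-bis(methoxymethoxy)phenyl]boronic acid F4.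
- Coupling and deprotection: Suzuki–Miyaura coupling of F4 with 3 (Pd(OAc)2, SPhos, K3PO4, toluene/H2O, 90 °C) should give methyl 3-[4-ethoxy-2,6-bis(methoxymethoxy)phenyl]-4-isopropoxybenzoate F5. HCl in MeOH then frees methyl 3-(4-ethoxy-2,6-dihydroxyphenyl)-4-isopropoxybenzoate F6.
- Return to the route: the two hydroxyls of F6 are equivalent, so one methylation (MeI, 1 equiv, K2CO3, acetone) can only lead to 13. Overmethylation is the price, and recovered F6 is recycled.

**Step 7.**
- What may go wrong: conjugate addition of an ortho-arylated phenoxide to an alkynoate deactivated by its para-alkoxy donor may be sluggish and reversible.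
- Approach of the fallback: it sets out from 13 and comes back at 22. It forms the C4–C4a bond first, and it would also answer a failure of step 8 or step 9.
- Sequence: C-acetylation ortho to the free hydroxyl (Ac2O, BF3·OEt2, 70 °C, acetate formation and Fries-type migration held ortho by boron chelation) should give methyl 3-(3-acetyl-4-ethoxy-2-hydroxy-6-methoxyphenyl)-4-isopropoxybenzoate F7. Claisen–Schmidt condensation with 4-isopropoxybenzaldehyde (KOH, EtOH/H2O) saponifies the benzoate at the same time. It gives 3-{4-ethoxy-2-hydroxy-3-[(E)-3-(4-isopropoxyphenyl)acryloyl]-6-methoxyphenyl}-4-isopropoxybenzoic acid F8. Oxidative cyclization of this 2'-hydroxychalcone (I2 cat., DMSO, 125 °C) gives 22.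
- Weak point: acetylation at C6 competes with acetylation at C4a, which is why the tethered closure is preferred in the main route.

**Step 3.**
- What may go wrong: elimination to the acetylide may be incomplete, transmetalation may be slow in the presence of lithium methoxide and amine, and the ynol ether may hydrate during isolation.
- Approach of the fallback: it sets out from 3 and comes back at 7. It builds the triple bond by elimination instead of coupling a preformed alkoxyalkyne.
- Sequence: iodine–magnesium exchange (i-PrMgCl·LiCl, THF, −40 °C) gives [2-isopropoxy-5-(methoxycarbonyl)phenyl]magnesium chloride F9. Acylation with N,2-dimethoxy-N-methylacetamide gives methyl 4-isopropoxy-3-(2-methoxyacetyl)benzoate F10. Chelation-controlled enolization and triflation (LiHMDS, PhNTf2, THF, −78 °C) give methyl 4-isopropoxy-3-[(Z)-2-methoxy-1-(trifluoromethylsulfonyloxy)ethenyl]benzoate F11. Anti elimination (KOt-Bu, THF, −78 °C) gives 7.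

**Further compounds**
F1 | step 4 | 5-ethoxybenzene-1,3-diol | CCOc1cc(O)cc(O)c1
F2 | step 4 | 1-ethoxy-3,5-bis(methoxymethoxy)benzene | CCOc1cc(OCOC)cc(OCOC)c1
F3 | step 4 | [4-ethoxy-2,6-bis(methoxymethoxy)phenyl]lithium | CCOc1cc(OCOC)c([Li])c(OCOC)c1
F4 | step 4 | [4-ethoxy-2,6-bis(methoxymethoxy)phenyl]boronic acid | CCOc1cc(OCOC)c(B(O)O)c(OCOC)c1
F5 | step 4 | methyl 3-[4-ethoxy-2,6-bis(methoxymethoxy)phenyl]-4-isopropoxybenzoate | CCOc1cc(OCOC)c(-c2cc(C(=O)OC)ccc2OC(C)C)c(OCOC)c1
F6 | step 4 | methyl 3-(4-ethoxy-2,6-dihydroxyphenyl)-4-isopropoxybenzoate | CCOc1cc(O)c(-c2cc(C(=O)OC)ccc2OC(C)C)c(O)c1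
F7 | step 7 | methyl 3-(3-acetyl-4-ethoxy-2-hydroxy-6-methoxyphenyl)-4-isopropoxybenzoate | CCOc1cc(OC)c(-c2cc(C(=O)OC)ccc2OC(C)C)c(O)c1C(C)=O
F8 | step 7 | 3-{4-ethoxy-2-hydroxy-3-[(E)-3-(4-isopropoxyphenyl)acryloyl]-6-methoxyphenyl}-4-isopropoxybenzoic acid | CCOc1cc(OC)c(-c2cc(C(=O)O)ccc2OC(C)C)c(O)c1C(=O)/C=C/c1ccc(OC(C)C)cc1
F9 | step 3 | [2-isopropoxy-5-(methoxycarbonyl)phenyl]magnesium chloride | COC(=O)c1ccc(OC(C)C)c([Mg]Cl)c1
F10 | step 3 | methyl 4-isopropoxy-3-(2-methoxyacetyl)benzoate | COCC(=O)c1cc(C(=O)OC)ccc1OC(C)C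
F11 | step 3 | methyl 4-isopropoxy-3-[(Z)-2-methoxy-1-(trifluoromethylsulfonyloxy)ethenyl]benzoate | CO/C=C(\OS(=O)(=O)C(F)(F)F)c1cc(C(=O)OC)ccc1OC(C)C
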